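## The problem

Target 25, (4R)-7-hydroxy-4-(4-hydroxy-3-methoxyphenyl)-5-[(E)-2-(4-hydroxy-3-methoxyphenyl)ethenyl]-3,4-dihydro-2H-chromen-2-one, is a 4-aryl-3,4-dihydrocoumarin. Benzene ring A (C4a, C5, C6, C7, C8, C8a) is fused to the six-membered lactone ring B (O1, C2, C3, C4, C4a, C8a). Ring A is a 1,2,3,5-tetrasubstituted benzene whose three contiguous substituents (the lactone oxygen on C8a, C4 on C4a, the styryl carbon Cα on C5) crowd C4a from both sides. Electrophilic substitution of a resorcinol or phloroglucinol core does not deliver this pattern cleanly. The only stereocentre is the doubly benzylic C4 (R); nothing else in the molecule can relay its configuration, so it must come from a chiral catalyst or reagent, and the aryl group on C4 sits peri to the styryl group on C5. The aryl ester of ring B opens with hydroxide, alkoxide or acidic methanol, and the three phenols must be masked towards organometallic reagents. The (E)-stilbene rules out hydrogenolysis and, because the para-hydroxystyryl unit is easily protonated next to the electron-rich C4 aryl ring, also rules out strong acid late in the route. The enabling feature is the row oxygen (C8a), carbon (C4a), carbon (C5): C4a and C5 can be the two carbons of an aryne polarised by the C8a oxygen, so that a styryl nucleophile enters at C5 and a one-carbon electrophile (the future C4) at C4a in one operation.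

## Retrosynthesis

**25 to 24.** Only O–Si bonds are cut, leading to the tris(triisopropylsilyl) ether 24. Silyl ethers are preferred to acetals at the end because buffered fluoride touches neither the lactone nor the stilbene, whereas acetal removal would need acid exactly where the protonated styryl group could alkylate the C4 aryl ring. The forward step must free three phenols without opening ring B.

**24 to 20 and 23.** The C4–aryl bond is cut, giving the flat, achiral coumarin 20 and the arylboronic acid 23. This removes the only stereocentre together with a whole aryl ring. The neighbouring cuts leave the stereochemical problem in place: O1–C2 would need an enantiopure 3,3-diarylpropanoic acid, and C4–C4a would need a chiral benzylic unit joined to the most hindered carbon of ring A. The forward reaction has to deliver the aryl group to one face of C3=C4 under catalyst control, beside the peri styryl group, and without base.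

**20 to 19 to 16 to 15.** Ring B is opened at O1–C2 and C3=C4. Coumarin 19 (silylated to 20) comes from salicylaldehyde 16 by olefination with a two-carbon stabilised phosphorus ylide and lactonisation through the acrylates 17 and 18. A Pechmann-type condensation of a 5-styrylresorcinol would have to choose between two ring positions under strong acid; here the regiochemistry is fixed because C4 is already attached to C4a as a formyl group. Hydrolysis of three methoxymethyl ethers links 16 to aldehyde 15, and the change of protecting group is placed at this stage, where acid is tolerable.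

**15 to 4, 10 and 11.** The C5–Cα and C4a–C4 bonds are cut together, giving aryne 13, the alkenyl Grignard reagent 10 and N,N-dimethylformamide 11. Aryne 13 arises from the iodoaryl sulfonate 4 through the magnesiated sulfonate 12, and addition of 10 gives the arylmagnesium 14. Formylation of a preformed 3,5-dioxygenated stilbene would have to distinguish C4a from the position between the two oxygens, and cross-coupling onto a 2-halobenzaldehyde only moves the 1,2,3,5 pattern into the halide. The aryne cut instead exchanges the tetrasubstituted ring for a sulfonate made from a symmetric triol and attaches both carbon substituents in one flask. The forward reaction must place carbon on C5 and magnesium on C4a, and keep the alkene geometry.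

**4 to 3 to 2 to 1.** The S–O and C–I bonds and two acetal C–O bonds are cut, leading back through iodophenol 3 and bis-ether 2 to phloroglucinol 1. Because all three hydroxyls of 1 are equivalent, only the degree of alkylation and the site of iodination (ortho to the free hydroxyl) have to be controlled.

**10 to 9 to 8 to 7 to 5.** The C–Mg bond is traced through alkenyllithium 9 to bromide 8, and the C–Br bond to the carboxyl group of acid 7, which is the methoxymethyl ether of ferulic acid 5 (formed through ester 6). The (E)-alkene is bought with 5, so no olefination is needed; the forward steps must exchange CO2H for Br and Br for Mg with retention.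

**23 to 22 to 21.** The B–O(pinacol) and O–Si bonds are cut, leading to the commercial phenol boronate 21 through its silyl ether 22. The phenol is masked because a free para-hydroxyarylboronic acid protodeboronates readily.

## Roads not taken

**Alternative 1:** Ring A is dismantled at C8–C8a and C6–C7, giving the cyclobutenone A2, which already carries the C4 stereocentre in its side chain, and the silyloxyacetylene A3. In the forward Danheiser benzannulation, heating opens A2 to a vinylketene, A3 adds by [2+2] cycloaddition, and a second ring opening and a six-electron closure give phenol A1.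
- Merits: every substituent of ring A is placed by the connectivity of the partners. The stereocentre is made early in an open-chain glutarate, far from the peri crowding. A1 has the C8a hydroxyl free for lactonisation and the C7 oxygen already differentiated.
- Weak points: A2 is a demanding target in itself (a 3-styrylcyclobutenone with a stereogenic benzylic carbon beside the ring). The cascade runs hot through a ketene conjugated with the styryl unit, which opens competing electrocyclisations and hydrogen shifts involving the C–H of the stereocentre. A3 is a sensitive reagent.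
- Comparison: in stereocontrol this road is better, since its stereocentre does not depend on a catalytic addition next to the C5 substituent. The chosen plan sets against this its short access to all partners from cheap commercial compounds, a ring A that never has to be built, and a stereo-defining catalyst whose antipode is equally available.

**Alternative 2:** Both guaiacyl–carbon bonds (Cβ–aryl of the stilbene and C4–aryl) are cut, giving the 5-vinylcoumarin A5 and two equivalents of the boronic acid A6. A palladium diacetate–phenanthroline catalyst under oxygen would arylate both alkenes by oxidative Heck reaction to give coumarin A4.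
- Merits: high convergence, one aryl reagent for both rings, the (E)-stilbene follows from the Heck mechanism, and no organomagnesium chemistry is needed.
- Weak points: A4 is a coumarin, so the C4 stereocentre still has to be made afterwards by an enantioselective conjugate reduction that spares the stilbene. The vinyl group and the hindered coumarin C4 differ greatly in rate, so forcing the second arylation invites over-arylation of the new stilbene and boronic acid homocoupling. A5 still needs a carbon substituent on C5 of a 5,7-dioxygenated coumarin, so the ring A pattern is only passed on to a precursor. The final acid removal of three methoxymethyl ethers falls at the acid-sensitive stage.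
- Comparison: in convergence, and probably in step count, this road is at least as good. The chosen plan sets against it an explicit solution of the ring A pattern, formation of the C4–aryl bond and the stereocentre in one precedented reaction, and a neutral final deprotection.

**Alternative 3:** The C4a–C5 bond is cut and ring A is unfolded into the open-chain triketo ester A8. In aqueous hydroxide the ester is saponified, the C4a methylene adds to the C5 styryl ketone, and dehydration and enolisation give the resorcinol acid A7.
- Merits: biomimetic, no protecting groups on ring A, the stereocentre is set beforehand in a simple chain, A7 lactonises on acidification, and there is no peri problem.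
- Weak points: the chain has two doubly activated methylenes (C6, C8) that are more acidic than the C4a methylene that has to react. The C5 carbonyl belongs to an enolised styryl 1,3-diketone and is the least electrophilic one. Pyranone formation, Michael addition of C8 to the styryl β-carbon, Claisen-type closure onto the ester and retro-aldol cleavage of the enone all compete. Preparing and handling A8 is delicate.
- Comparison: in protecting-group economy and in placing the stereocentre early this road is superior. The chosen plan sets against it a regiochemistry governed by one substituent effect instead of a competition among several enolates, and stable, isolable intermediates throughout.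

Key step: step 7

Assumption: the (R)-bisphosphine is taken to deliver the aryl group to the same face of the coumarin as in 5-unsubstituted coumarins, where it gives (R)-4-arylchroman-2-ones; the CIP ranking at C4 (C4a > aryl > C3 > H) is the same in 24, and the ligand antipode would be used should the first run show the opposite sense.

## Route

Step 1
Reactants: 1 phloroglucinol (benzene-1,3,5-triol)
Product: 2 3,5-bis(methoxymethoxy)phenol
Conditions: MOMCl (2.0 equiv), i-Pr2NEt (2.2 equiv), DMF, 0 °C → rt
Reagents that add atoms: chloromethyl methyl ether (MOMCl), COCCl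
Why: O-alkylation of phenols with a chloromethyl ether (acetal formation); it is statistical, but all three hydroxyls are equivalent, so only the degree of alkylation matters, the bis-ether being separated by chromatography and the mono- and tris-ethers recycled.

Step 2
Reactants: 2 3,5-bis(methoxymethoxy)phenol
Product: 3 2-iodo-3,5-bis(methoxymethoxy)phenol
Conditions: NIS (1.0 equiv), CH2Cl2, −40 → 0 °C, dark
Reagents that add atoms: N-iodosuccinimide (NIS), O=C1CCC(=O)N1I
Why: Electrophilic aromatic iodination; C2 is activated by the ortho hydroxyl and by one ortho and one para ether and is less hindered than C4 between the two methoxymethoxy groups, and hydrogen bonding of the phenol to the N-iodoimide favours ortho delivery, the preference expected from the halogenation of 3,5-dialkoxyphenols. One equivalent at low temperature should limit di-iodination.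

Step 3
Reactants: 3 2-iodo-3,5-bis(methoxymethoxy)phenol
Product: 4 2-iodo-3,5-bis(methoxymethoxy)phenyl 4-chlorobenzenesulfonate
Conditions: 4-ClC6H4SO2Cl, Et3N, DMAP (cat.), CH2Cl2, 0 °C → rt
Reagents that add atoms: 4-chlorobenzenesulfonyl chloride, O=S(=O)(Cl)c1ccc(Cl)cc1
Why: O-sulfonylation of a phenol under amine base; this arenesulfonate is a leaving group that should stay in place at −78 °C after metalation of the neighbouring carbon and leave only on warming.

Step 4
Reactants: 5 ferulic acid, (E)-3-(4-hydroxy-3-methoxyphenyl)prop-2-enoic acid
Product: 7 (E)-3-[3-methoxy-4-(methoxymethoxy)phenyl]prop-2-enoic acid, via methoxymethyl ester 6 (not isolated)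
Conditions: MOMCl (2.3 equiv), i-Pr2NEt, CH2Cl2, 0 °C → rt; then LiOH, THF/MeOH/H2O, rt; 1 M HCl to pH 4, 0 °C
Reagents that add atoms: chloromethyl methyl ether (MOMCl), COCCl; lithium hydroxide, [Li+].[OH-]
Why: Both acidic hydroxyls are alkylated, and the methoxymethyl ester 6 is then saponified by acyl–oxygen cleavage while the aryl methoxymethyl ether is inert to hydroxide; brief cold acidification to pH 4 should leave the acetal intact.

Step 5
Reactants: 7 (E)-3-[3-methoxy-4-(methoxymethoxy)phenyl]prop-2-enoic acid
Product: 8 4-[(E)-2-bromoethenyl]-2-methoxy-1-(methoxymethoxy)benzene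
Conditions: NBS (1.05 equiv), LiOAc (0.1 equiv), MeCN/H2O, rt
Reagents that add atoms: N-bromosuccinimide (NBS), O=C1CCC(=O)N1Br
Why: Catalytic Hunsdiecker-type bromodecarboxylation of an electron-rich cinnamic acid: bromonium transfer to the alkene of the carboxylate, assisted by the para oxygen, is followed by loss of CO2 and should give the (E)-bromoalkene; the neutral conditions spare the acetal.

Step 6
Reactants: 8 4-[(E)-2-bromoethenyl]-2-methoxy-1-(methoxymethoxy)benzene
Product: 10 (E)-2-[3-methoxy-4-(methoxymethoxy)phenyl]ethenylmagnesium bromide, via alkenyllithium 9 (not isolated)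
Conditions: t-BuLi (2.0 equiv), Et2O, −78 °C; MgBr2·OEt2 (1.1 equiv), Et2O/THF, −78 → 0 °C
Reagents that add atoms: magnesium bromide diethyl etherate, Br[Mg]Br.CCOCC
Why: Bromine–lithium exchange of an alkenyl bromide and transmetalation to magnesium both proceed with retention of alkene geometry, whereas direct magnesium insertion passes through configurationally labile vinyl radicals; the second equivalent of t-BuLi destroys the t-BuBr formed. The reagent is kept as a titrated ethereal solution and used directly.

Step 7
Reactants: 4 2-iodo-3,5-bis(methoxymethoxy)phenyl 4-chlorobenzenesulfonate; 10 (E)-2-[3-methoxy-4-(methoxymethoxy)phenyl]ethenylmagnesium bromide; 11 N,N-dimethylformamide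
Product: 15 2,4-bis(methoxymethoxy)-6-[(E)-2-[3-methoxy-4-(methoxymethoxy)phenyl]ethenyl]benzaldehyde, via magnesiated aryl sulfonate 12 (not isolated), via 3,5-bis(methoxymethoxy)benzyne 13 (not isolated), via arylmagnesium bromide 14 (not isolated)
Conditions: i-PrMgCl·LiCl (1.05 equiv), THF, −78 °C; 10 (2.5 equiv), −78 °C → rt; DMF (5 equiv), 0 °C → rt; aq NH4Cl
Reagents that add atoms: none
Why: Aryne carbomagnesiation with electrophilic trapping: iodine–magnesium exchange at −78 °C converts 4 into the ortho-magnesiated sulfonate 12, which on warming expels magnesium 4-chlorobenzenesulfonate to give aryne 13; the alkenyl carbon–magnesium bond of 10 adds across the strained triple bond to give arylmagnesium 14, and DMF 11 formylates it, the aldehyde being released from the hemiaminal salt on aqueous work-up. The closest known reaction type is the addition of aryl or allyl Grignard reagents and of magnesium amides or thiolates to arynes released from 2-iodoaryl sulfonates or ortho-haloaryl metals, followed by trapping of the new arylmagnesium with an electrophile; the alkenyl Grignard reagent is a further sp2 nucleophile within that class. The step closes no ring and creates no stereocentre. It needs regioselectivity, which the methoxymethoxy group beside the triple bond (the future C8a oxygen) provides: its inductive pull and the resulting distortion of the aryne make the remote carbon (future C5) the electrophilic one, and magnesium ends up on the carbon next to the oxygen (future C4a), where it is stabilised inductively and by chelation; the second ether, para to that carbon, is too remote to reverse the preference. It needs chemoselective capture of 13, secured by using only a slight excess of i-PrMgCl·LiCl and by having 10 present in excess before the elimination sets in, so that isopropyl transfer and addition of 12 to 13 are outrun. It needs retention of the (E) geometry, which follows from addition at the sp2 carbon–magnesium bond without rehybridisation of the alkenyl carbon. DMF is small enough to reach the magnesium flanked by the ether and the new styryl group.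

Step 8
Reactants: 15 2,4-bis(methoxymethoxy)-6-[(E)-2-[3-methoxy-4-(methoxymethoxy)phenyl]ethenyl]benzaldehyde
Product: 16 2,4-dihydroxy-6-[(E)-2-(4-hydroxy-3-methoxyphenyl)ethenyl]benzaldehyde
Conditions: 3 M HCl (aq), THF, 50 °C, argon
Reagents that add atoms: none
Why: Acid hydrolysis of three aryl methoxymethyl acetals; here the formyl group deactivates ring A and no nucleophilic arene sits beside the stilbene, so the acid should do less harm than it would at the end of the route.

Step 9
Reactants: 16 2,4-dihydroxy-6-[(E)-2-(4-hydroxy-3-methoxyphenyl)ethenyl]benzaldehyde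
Product: 19 7-hydroxy-5-[(E)-2-(4-hydroxy-3-methoxyphenyl)ethenyl]-2H-chromen-2-one, via (E)-acrylate ester 17 (not isolated), via (Z)-acrylate ester 18 (not isolated)
Conditions: Ph3P=CHCO2Et (2.5 equiv), PhNEt2, reflux (ca. 215 °C), argon
Reagents that add atoms: ethyl (triphenylphosphoranylidene)acetate, CCOC(=O)C=P(c1ccccc1)(c1ccccc1)c1ccccc1
Why: Wittig olefination of the salicylaldehyde, thermal E to Z equilibration of the acrylate and lactonisation onto the ortho hydroxyl, the one-pot coumarin synthesis that is used with unprotected di- and trihydroxybenzaldehydes. The stilbene is already the thermodynamic (E) isomer and should not be affected.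

Step 10
Reactants: 19 7-hydroxy-5-[(E)-2-(4-hydroxy-3-methoxyphenyl)ethenyl]-2H-chromen-2-one
Product: 20 5-[(E)-2-[3-methoxy-4-(triisopropylsilyloxy)phenyl]ethenyl]-7-(triisopropylsilyloxy)-2H-chromen-2-one
Conditions: TIPSCl (2.5 equiv), imidazole, DMF, rt
Reagents that add atoms: chlorotriisopropylsilane (TIPSCl), CC(C)[Si](Cl)(C(C)C)C(C)C
Why: O-silylation of both phenols; the bulky triisopropylsilyl ethers should survive the warm aqueous dioxane of step 13 better than smaller silyl groups and still fall to fluoride at the end.

Step 11
Reactants: 21 2-methoxy-4-(4,4,5,5-tetramethyl-1,3,2-dioxaborolan-2-yl)phenol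
Product: 22 triisopropyl[2-methoxy-4-(4,4,5,5-tetramethyl-1,3,2-dioxaborolan-2-yl)phenoxy]silane
Conditions: TIPSCl (1.2 equiv), imidazole, DMF, rt
Reagents that add atoms: chlorotriisopropylsilane (TIPSCl), CC(C)[Si](Cl)(C(C)C)C(C)C
Why: O-silylation; it masks the electron-rich phenol, which would otherwise be oxidised by periodate in step 12 and would speed protodeboronation in step 13.

Step 12
Reactants: 22 triisopropyl[2-methoxy-4-(4,4,5,5-tetramethyl-1,3,2-dioxaborolan-2-yl)phenoxy]silane
Product: 23 [3-methoxy-4-(triisopropylsilyloxy)phenyl]boronic acid
Conditions: NaIO4, NH4OAc, acetone/H2O, rt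
Reagents that add atoms: water, O
Why: Hydrolysis of the pinacol boronate is driven to completion by periodate glycol cleavage of the released diol, under near-neutral conditions that should leave the aryl silyl ether untouched.

Step 13
Reactants: 20 5-[(E)-2-[3-methoxy-4-(triisopropylsilyloxy)phenyl]ethenyl]-7-(triisopropylsilyloxy)-2H-chromen-2-one; 23 [3-methoxy-4-(triisopropylsilyloxy)phenyl]boronic acid
Product: 24 (4R)-4-[3-methoxy-4-(triisopropylsilyloxy)phenyl]-5-[(E)-2-[3-methoxy-4-(triisopropylsilyloxy)phenyl]ethenyl]-7-(triisopropylsilyloxy)-3,4-dihydro-2H-chromen-2-one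
Conditions: Rh(acac)(C2H4)2 (3 mol %), (R)-SEGPHOS (3.3 mol %), 23 (4 equiv, in portions), 1,4-dioxane/H2O (10:1), 60 °C
Reagents that add atoms: none
Why: Rhodium-catalysed asymmetric 1,4-addition of an arylboronic acid to a coumarin: transmetalation gives an aryl complex of monovalent rhodium, the chiral bisphosphine selects the enantioface of C3=C4 for insertion, and water protonates the rhodium enolate, so C4 is set by the catalyst alone, the (R)-ligand being the one that gives (R)-4-arylchroman-2-ones. The base-free medium should leave the lactone and silyl ethers intact, and the unactivated stilbene should not insert.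

Step 14
Reactants: 24 (4R)-4-[3-methoxy-4-(triisopropylsilyloxy)phenyl]-5-[(E)-2-[3-methoxy-4-(triisopropylsilyloxy)phenyl]ethenyl]-7-(triisopropylsilyloxy)-3,4-dihydro-2H-chromen-2-one
Product: 25 (4R)-7-hydroxy-4-(4-hydroxy-3-methoxyphenyl)-5-[(E)-2-(4-hydroxy-3-methoxyphenyl)ethenyl]-3,4-dihydro-2H-chromen-2-one
Conditions: TBAF (3.3 equiv), AcOH (3.5 equiv), THF, 0 °C → rt
Reagents that add atoms: none
Why: Fluoride-induced cleavage of aryl silyl ethers; acetic acid buffers the phenoxides so that the aryl ester of ring B should not be opened, and C4, which is not α to the carbonyl, cannot epimerise by enolisation.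

## Compound list

1 | phloroglucinol (benzene-1,3,5-triol) | Oc1cc(O)cc(O)c1 | starting material
2 | 3,5-bis(methoxymethoxy)phenol | COCOc1cc(O)cc(OCOC)c1 | intermediate
3 | 2-iodo-3,5-bis(methoxymethoxy)phenol | COCOc1cc(O)c(I)c(OCOC)c1 | intermediate
4 | 2-iodo-3,5-bis(methoxymethoxy)phenyl 4-chlorobenzenesulfonate | COCOc1cc(OCOC)c(I)c(OS(=O)(=O)c2ccc(Cl)cc2)c1 | intermediate
5 | ferulic acid, (E)-3-(4-hydroxy-3-methoxyphenyl)prop-2-enoic acid | COc1cc(/C=C/C(=O)O)ccc1O | starting material
6 | methoxymethyl (E)-3-[3-methoxy-4-(methoxymethoxy)phenyl]prop-2-enoate | COCOC(=O)/C=C/c1ccc(OCOC)c(OC)c1 | intermediate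
7 | (E)-3-[3-methoxy-4-(methoxymethoxy)phenyl]prop-2-enoic acid | COCOc1ccc(/C=C/C(=O)O)cc1OC | intermediate
8 | 4-[(E)-2-bromoethenyl]-2-methoxy-1-(methoxymethoxy)benzene | COCOc1ccc(/C=C/Br)cc1OC | intermediate
9 | (E)-2-[3-methoxy-4-(methoxymethoxy)phenyl]ethenyllithium | COCOc1ccc(/C=C/[Li])cc1OC | intermediate
10 | (E)-2-[3-methoxy-4-(methoxymethoxy)phenyl]ethenylmagnesium bromide | COCOc1ccc(/C=C/[Mg]Br)cc1OC | intermediate
11 | N,N-dimethylformamide | CN(C)C=O | starting material
12 | 2-(4-chlorobenzenesulfonyloxy)-4,6-bis(methoxymethoxy)phenylmagnesium chloride | COCOc1cc(OCOC)c([Mg]Cl)c(OS(=O)(=O)c2ccc(Cl)cc2)c1 | intermediate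
13 | 3,5-bis(methoxymethoxy)benzyne (1,2-didehydro-3,5-bis(methoxymethoxy)benzene) | COCOC1=CC(OCOC)=CC#C1 | intermediate
14 | 2,4-bis(methoxymethoxy)-6-[(E)-2-[3-methoxy-4-(methoxymethoxy)phenyl]ethenyl]phenylmagnesium bromide | COCOc1cc(OCOC)c([Mg]Br)c(/C=C/c2ccc(OCOC)c(OC)c2)c1 | intermediate
15 | 2,4-bis(methoxymethoxy)-6-[(E)-2-[3-methoxy-4-(methoxymethoxy)phenyl]ethenyl]benzaldehyde | O=Cc1c(OCOC)cc(OCOC)cc1/C=C/c1ccc(OCOC)c(OC)c1 | intermediate
16 | 2,4-dihydroxy-6-[(E)-2-(4-hydroxy-3-methoxyphenyl)ethenyl]benzaldehyde | O=Cc1c(O)cc(O)cc1/C=C/c1ccc(O)c(OC)c1 | intermediate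
17 | ethyl (E)-3-[2,4-dihydroxy-6-[(E)-2-(4-hydroxy-3-methoxyphenyl)ethenyl]phenyl]prop-2-enoate | CCOC(=O)/C=C/c1c(O)cc(O)cc1/C=C/c1ccc(O)c(OC)c1 | intermediate
18 | ethyl (Z)-3-[2,4-dihydroxy-6-[(E)-2-(4-hydroxy-3-methoxyphenyl)ethenyl]phenyl]prop-2-enoate | CCOC(=O)/C=C\c1c(O)cc(O)cc1/C=C/c1ccc(O)c(OC)c1 | intermediate
19 | 7-hydroxy-5-[(E)-2-(4-hydroxy-3-methoxyphenyl)ethenyl]-2H-chromen-2-one | O=c1ccc2c(/C=C/c3ccc(O)c(OC)c3)cc(O)cc2o1 | intermediate
20 | 5-[(E)-2-[3-methoxy-4-(triisopropylsilyloxy)phenyl]ethenyl]-7-(triisopropylsilyloxy)-2H-chromen-2-one | O=c1ccc2c(/C=C/c3ccc(O[Si](C(C)C)(C(C)C)C(C)C)c(OC)c3)cc(O[Si](C(C)C)(C(C)C)C(C)C)cc2o1 | intermediate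
21 | 2-methoxy-4-(4,4,5,5-tetramethyl-1,3,2-dioxaborolan-2-yl)phenol (4-hydroxy-3-methoxyphenylboronic acid pinacol ester) | COc1cc(B2OC(C)(C)C(C)(C)O2)ccc1O | starting material
22 | triisopropyl[2-methoxy-4-(4,4,5,5-tetramethyl-1,3,2-dioxaborolan-2-yl)phenoxy]silane | COc1cc(B2OC(C)(C)C(C)(C)O2)ccc1O[Si](C(C)C)(C(C)C)C(C)C | intermediate
23 | [3-methoxy-4-(triisopropylsilyloxy)phenyl]boronic acid | COc1cc(B(O)O)ccc1O[Si](C(C)C)(C(C)C)C(C)C | intermediate
24 | (4R)-4-[3-methoxy-4-(triisopropylsilyloxy)phenyl]-5-[(E)-2-[3-methoxy-4-(triisopropylsilyloxy)phenyl]ethenyl]-7-(triisopropylsilyloxy)-3,4-dihydro-2H-chromen-2-one | COc1cc(/C=C/c2cc(O[Si](C(C)C)(C(C)C)C(C)C)cc3c2[C@@H](c2ccc(O[Si](C(C)C)(C(C)C)C(C)C)c(OC)c2)CC(=O)O3)ccc1O[Si](C(C)C)(C(C)C)C(C)C | intermediate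
25 | (4R)-7-hydroxy-4-(4-hydroxy-3-methoxyphenyl)-5-[(E)-2-(4-hydroxy-3-methoxyphenyl)ethenyl]-3,4-dihydro-2H-chromen-2-one | COc1cc(/C=C/c2cc(O)cc3c2[C@@H](c2ccc(O)c(OC)c2)CC(=O)O3)ccc1O | target

## Step count and least certain steps

Total step count: 14. Longest linear sequence: 9 steps (steps 4, 5, 6, 7, 8, 9, 10, 13, 14 from 5; the sequence 1, 2, 3, 7, 8, 9, 10, 13, 14 from 1 is equally long).

**Step 7 (key step).** The most likely failure is capture of the aryne by the wrong partner: isopropyl transfer from residual exchange reagent, addition of 12 to 13, or attack of 10 at the sulfonyl sulfur of 4 or 12 before the elimination sets in. Incomplete regiocontrol or erosion of the alkene geometry would come second. Fallback (sets out from 2 and 10, returns at 15): the same two bonds are made one after the other on the same carbons without an aryne. Phenol 2 is formylated ortho to the hydroxyl by the magnesium-mediated method (MgCl2, Et3N, paraformaldehyde, MeCN, reflux) to give 2-hydroxy-4,6-bis(methoxymethoxy)benzaldehyde F1. Its hydrogen-bonded hydroxyl is converted with Tf2O and pyridine into 2-formyl-3,5-bis(methoxymethoxy)phenyl trifluoromethanesulfonate F2. Grignard reagent 10 is quenched with 2-isopropoxy-4,4,5,5-tetramethyl-1,3,2-dioxaborolane to give 2-[(E)-2-[3-methoxy-4-(methoxymethoxy)phenyl]ethenyl]-4,4,5,5-tetramethyl-1,3,2-dioxaborolane F3. Suzuki–Miyaura coupling of F2 with F3 (Pd(PPh3)4, K3PO4, dioxane/H2O, 80 °C) should then give 15.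

**Step 13.** The most likely failure is slow insertion: the peri styryl group hinders C4, and the 7-oxygenated coumarin is a weak acceptor, so protodeboronation of 23 may outrun the addition; the crowding may also lower the enantioface discrimination. Fallback (sets out from 20 and 23, returns at 24): the aryl group is introduced without a stereochemical demand, and the stereocentre is then set by a small hydride nucleophile. Oxidative Heck arylation of 20 with 23 (Pd(OAc)2, 1,10-phenanthroline, O2, DMF, 80 °C), which ends in β-hydride elimination, should give 4-[3-methoxy-4-(triisopropylsilyloxy)phenyl]-5-[(E)-2-[3-methoxy-4-(triisopropylsilyloxy)phenyl]ethenyl]-7-(triisopropylsilyloxy)-2H-chromen-2-one F4. Copper hydride asymmetric conjugate reduction of F4 (Cu(OAc)2·H2O, DTBM-SEGPHOS, (EtO)2MeSiH in slight excess, t-BuOH, toluene, 0 °C), with the ligand enantiomer chosen on an analytical run, should give 24; the stilbene, being unactivated, should be left alone.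

**Step 2.** The most likely failure is iodination at C4 (para to the hydroxyl, between the two ethers) or twice, which would lower the supply of 3 and complicate its purification. Fallback (sets out from 2, returns at 3): the position is fixed by directed ortho-metalation instead of electrophilic substitution. Phenol 2 is converted with ClCONEt2 and NaH into 3,5-bis(methoxymethoxy)phenyl N,N-diethylcarbamate F5. Lithiation with s-BuLi/TMEDA in THF at −78 °C, between the carbamate and the neighbouring ether, followed by I2, should give 2-iodo-3,5-bis(methoxymethoxy)phenyl N,N-diethylcarbamate F6. Hydrolysis of the carbamate (NaOH, EtOH, reflux) gives 3.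

**Step 9.** The most likely failure is incomplete lactonisation (the acidic 4-hydroxyl protonates the ylide, and the (E)-acrylate 17 must isomerise to 18) together with thermal degradation of the electron-rich triphenol at the temperature required. Fallback (sets out from 16, returns at 20 and so also replaces step 10): the lactone is closed at moderate temperature with the geometry enforced by the ring. The two phenols that are not hydrogen-bonded to the formyl group are silylated selectively (TIPSCl, 2.1 equiv, imidazole, CH2Cl2, 0 °C) to give 2-hydroxy-6-[(E)-2-[3-methoxy-4-(triisopropylsilyloxy)phenyl]ethenyl]-4-(triisopropylsilyloxy)benzaldehyde F7. (Triphenylphosphoranylidene)ketene in refluxing toluene acylates the remaining hydroxyl to give 2-formyl-3-[(E)-2-[3-methoxy-4-(triisopropylsilyloxy)phenyl]ethenyl]-5-(triisopropylsilyloxy)phenyl (triphenylphosphoranylidene)acetate F8, which should close by intramolecular Wittig reaction to 20.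

## Further compounds

F1 | step 7 | 2-hydroxy-4,6-bis(methoxymethoxy)benzaldehyde | O=Cc1c(O)cc(OCOC)cc1OCOC
F2 | step 7 | 2-formyl-3,5-bis(methoxymethoxy)phenyl trifluoromethanesulfonate | O=Cc1c(OCOC)cc(OCOC)cc1OS(=O)(=O)C(F)(F)F
F3 | step 7 | 2-[(E)-2-[3-methoxy-4-(methoxymethoxy)phenyl]ethenyl]-4,4,5,5-tetramethyl-1,3,2-dioxaborolane | COCOc1ccc(/C=C/B2OC(C)(C)C(C)(C)O2)cc1OC
F4 | step 13 | 4-[3-methoxy-4-(triisopropylsilyloxy)phenyl]-5-[(E)-2-[3-methoxy-4-(triisopropylsilyloxy)phenyl]ethenyl]-7-(triisopropylsilyloxy)-2H-chromen-2-one | O=c1cc(-c2ccc(O[Si](C(C)C)(C(C)C)C(C)C)c(OC)c2)c2c(/C=C/c3ccc(O[Si](C(C)C)(C(C)C)C(C)C)c(OC)c3)cc(O[Si](C(C)C)(C(C)C)C(C)C)cc2o1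
F5 | step 2 | 3,5-bis(methoxymethoxy)phenyl N,N-diethylcarbamate | CCN(CC)C(=O)Oc1cc(OCOC)cc(OCOC)c1
F6 | step 2 | 2-iodo-3,5-bis(methoxymethoxy)phenyl N,N-diethylcarbamate | CCN(CC)C(=O)Oc1cc(OCOC)cc(OCOC)c1I
F7 | step 9 | 2-hydroxy-6-[(E)-2-[3-methoxy-4-(triisopropylsilyloxy)phenyl]ethenyl]-4-(triisopropylsilyloxy)benzaldehyde | O=Cc1c(O)cc(O[Si](C(C)C)(C(C)C)C(C)C)cc1/C=C/c1ccc(O[Si](C(C)C)(C(C)C)C(C)C)c(OC)c1
F8 | step 9 | 2-formyl-3-[(E)-2-[3-methoxy-4-(triisopropylsilyloxy)phenyl]ethenyl]-5-(triisopropylsilyloxy)phenyl (triphenylphosphoranylidene)acetate | O=Cc1c(OC(=O)C=P(c2ccccc2)(c2ccccc2)c2ccccc2)cc(O[Si](C(C)C)(C(C)C)C(C)C)cc1/C=C/c1ccc(O[Si](C(C)C)(C(C)C)C(C)C)c(OC)c1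
A1 | alternative 1 | methyl (3R)-3-[2-hydroxy-6-[(E)-2-[3-methoxy-4-(methoxymethoxy)phenyl]ethenyl]-4-(triisopropylsilyloxy)phenyl]-3-[3-methoxy-4-(methoxymethoxy)phenyl]propanoate | COC(=O)C[C@H](c1ccc(OCOC)c(OC)c1)c1c(O)cc(O[Si](C(C)C)(C(C)C)C(C)C)cc1/C=C/c1ccc(OCOC)c(OC)c1
A2 | alternative 1 | methyl (3S)-3-[3-methoxy-4-(methoxymethoxy)phenyl]-3-[2-[(E)-2-[3-methoxy-4-(methoxymethoxy)phenyl]ethenyl]-4-oxocyclobut-2-en-1-yl]propanoate (either configuration at the ring carbon) | COC(=O)C[C@H](c1ccc(OCOC)c(OC)c1)C1C(=O)C=C1/C=C/c1ccc(OCOC)c(OC)c1
A3 | alternative 1 | (ethynyloxy)triisopropylsilane | C#CO[Si](C(C)C)(C(C)C)C(C)C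
A4 | alternative 2 | 4-[3-methoxy-4-(methoxymethoxy)phenyl]-7-(methoxymethoxy)-5-[(E)-2-[3-methoxy-4-(methoxymethoxy)phenyl]ethenyl]-2H-chromen-2-one | O=c1cc(-c2ccc(OCOC)c(OC)c2)c2c(/C=C/c3ccc(OCOC)c(OC)c3)cc(OCOC)cc2o1
A5 | alternative 2 | 5-ethenyl-7-(methoxymethoxy)-2H-chromen-2-one | C=Cc1cc(OCOC)cc2oc(=O)ccc12
A6 | alternative 2 | [3-methoxy-4-(methoxymethoxy)phenyl]boronic acid | COCOc1ccc(B(O)O)cc1OC
A7 | alternative 3 | (3R)-3-[2,4-dihydroxy-6-[(E)-2-[3-methoxy-4-(methoxymethoxy)phenyl]ethenyl]phenyl]-3-[3-methoxy-4-(methoxymethoxy)phenyl]propanoic acid | OC(=O)C[C@H](c1ccc(OCOC)c(OC)c1)c1c(O)cc(O)cc1/C=C/c1ccc(OCOC)c(OC)c1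
A8 | alternative 3 | methyl (3R,10E)-3,11-bis[3-methoxy-4-(methoxymethoxy)phenyl]-5,7,9-trioxoundec-10-enoate | COC(=O)C[C@H](c1ccc(OCOC)c(OC)c1)CC(=O)CC(=O)CC(=O)/C=C/c1ccc(OCOC)c(OC)c1
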